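**Retrosynthetic overview**
1. The last operations are hydrogenolysis of two benzyl groups and hydrolysis of a dioxolane. Before them, the depside C(=O)–OAr bond is cut into a protected ring A acid and benzyl olivetolate (ring B).
2. The key C–C cut is ArCH2–C(=O)C5H11 in the ring A side chain. It is made by a crossed Claisen-type condensation of the lithiated o-toluate (a vinylogous ester enolate, from methyl orsellinate) with the Weinreb amide of hexanoic acid.
3. Ring B comes from Michael addition of dimethyl malonate to (E)-non-3-en-2-one, Dieckmann closure and bromination–dehydrobromination to methyl olivetolate. The methyl ester is then exchanged for benzyl by way of the bis(benzyl ether).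
4. Ring order: ring A is bought as an arene. The ring B carbocycle closes in step 7 and is aromatised in step 8. The temporary dioxolane ring closes in step 5 and opens in step 14.

Assumption 1: the target SMILES has no stereocentre and no stereogenic double bond, so the compound is achiral and no enantiomer has to be selected. The transient stereocentres in 8 and 14–16 are racemic and are erased later.
Assumption 2: simple proton-transfer forms of a numbered compound (phenoxides, carboxylates, the free base of 2) are treated as that compound. The carbanion 7 is numbered because it is the nucleophile of the key step.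

**Step 1**
Reactants: 1 hexanoyl chloride; 2 N,O-dimethylhydroxylamine hydrochloride
Product: 3 N-methoxy-N-methylhexanamide
Conditions: K2CO3 (2.5 equiv), CH2Cl2/H2O (1:1), 0 °C to rt, 2 h
Reagents that add atoms: none
Why: Schotten–Baumann acylation, in which K2CO3 frees the amine of 2, the amine attacks the acid chloride much faster than water does, and the Weinreb amide formed is stable to the cold aqueous base.

**Step 2**
Reactants: 4 methyl 2,4-dihydroxy-6-methylbenzoate (methyl orsellinate)
Product: 5 methyl 2-hydroxy-4-methoxy-6-methylbenzoate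
Conditions: MeI (1.05 equiv), K2CO3 (1.1 equiv), acetone, reflux, 6 h
Reagents that add atoms: iodomethane, CI
Why: Williamson ether synthesis that stops at the 4-OH, because the 2-OH is locked in a hydrogen bond to the ester carbonyl and is not ionised by one equivalent of K2CO3 in acetone.

**Step 3**
Reactants: 5 methyl 2-hydroxy-4-methoxy-6-methylbenzoate
Product: 6 methyl 2-(benzyloxy)-4-methoxy-6-methylbenzoate
Conditions: BnBr (1.3 equiv), K2CO3 (2.5 equiv), DMF, 60 °C, 12 h
Reagents that add atoms: benzyl bromide, BrCc1ccccc1
Why: Williamson benzylation in a polar aprotic solvent at 60 °C overcomes the hydrogen bond and removes the last acidic proton before the strong-base step, using a group that leaves at the end by hydrogenolysis.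

**Step 4 (key step)**
Reactants: 6 methyl 2-(benzyloxy)-4-methoxy-6-methylbenzoate; 3 N-methoxy-N-methylhexanamide
Product: 9 methyl 2-(benzyloxy)-4-methoxy-6-(2-oxoheptyl)benzoate, via lithiated toluate 7 (not isolated), via lithium hemiaminal adduct 8 (not isolated)
Conditions: LiN(iPr)2 (2.2 equiv, commercial solution), THF, −78 °C, 15 min; then 3 (1.3 equiv), −78 °C, 1 h; AcOH quench at −78 °C
Reagents that add atoms: none
Why: Crossed Claisen-type condensation, in which LiN(iPr)2 deprotonates the ortho-methyl group to the vinylogous ester enolate 7 (lateral lithiation), 7 adds to Weinreb amide 3 to give the chelated adduct 8 that resists a second addition and releases the ketone only at the cold acid quench, the second equivalent of base covers any acidic ketone formed early, and no stereocentre remains in 9.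

**Step 5**
Reactants: 9 methyl 2-(benzyloxy)-4-methoxy-6-(2-oxoheptyl)benzoate
Product: 10 methyl 2-(benzyloxy)-4-methoxy-6-[(2-pentyl-1,3-dioxolan-2-yl)methyl]benzoate
Conditions: Me3SiOCH2CH2OSiMe3 (2 equiv), Me3SiOSO2CF3 (5 mol %), CH2Cl2, −78 to −20 °C, 6 h; pyridine quench
Reagents that add atoms: 1,2-bis(trimethylsilyloxy)ethane, C[Si](C)(C)OCCO[Si](C)(C)C
Why: Noyori ketalisation runs aprotic and cold, so the enolisable benzyl ketone is masked as a dioxolane without the acid- or heat-driven enol lactonisation onto the neighbouring ester that would give an isocoumarin.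

**Step 6**
Reactants: 10 methyl 2-(benzyloxy)-4-methoxy-6-[(2-pentyl-1,3-dioxolan-2-yl)methyl]benzoate
Product: 11 2-(benzyloxy)-4-methoxy-6-[(2-pentyl-1,3-dioxolan-2-yl)methyl]benzoic acid
Conditions: KOH (10 equiv), DMSO/H2O (4:1), 95 °C, 16 h; cold aq. KHSO4 to pH 4 at 0 °C, EtOAc extraction, used at once
Reagents that add atoms: potassium hydroxide, [K+].[OH-]
Why: Saponification (BAc2) of the doubly ortho-substituted ester needs poorly solvated hydroxide in hot aqueous DMSO, conditions to which the ketal, benzyl ether and methyl ether are inert, and the brief cold acidification to pH 4 spares the dioxolane.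

**Step 7**
Reactants: 12 dimethyl malonate; 13 (E)-non-3-en-2-one
Product: 15 methyl 2-hydroxy-4-oxo-6-pentylcyclohex-2-ene-1-carboxylate (racemic), via Michael adduct 14 (not isolated)
Conditions: NaOMe (1.1 equiv), 12 (1.1 equiv), MeOH, rt; then 13, reflux, 4 h; aq. HCl to pH 3
Reagents that add atoms: none
Why: Michael addition of sodium dimethyl malonate to the enone gives 14, whose methyl-ketone enolate closes onto one ester (Dieckmann-type intramolecular Claisen condensation), the sequence is pulled forward by the stabilised enolate of the cyclic 1,3-dione, and the two new stereocentres are racemic and are erased in step 8.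

**Step 8**
Reactants: 15 methyl 2-hydroxy-4-oxo-6-pentylcyclohex-2-ene-1-carboxylate
Product: 17 methyl 2,4-dihydroxy-6-pentylbenzoate (methyl olivetolate), via bromo enol 16 (not isolated)
Conditions: Br2 (1.0 equiv), DMF, 0 °C, 1 h; then 80 °C, 12 h; aq. Na2S2O3 wash
Reagents that add atoms: none
Why: Bromination–dehydrobromination aromatisation, in which the enolised 1,3-dione takes up one bromine and warming in DMF expels HBr so the dienone tautomerises to the resorcinol, at a temperature well below that at which the ester would be lost.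

**Step 9**
Reactants: 17 methyl 2,4-dihydroxy-6-pentylbenzoate
Product: 18 methyl 2,4-bis(benzyloxy)-6-pentylbenzoate
Conditions: BnBr (2.5 equiv), K2CO3 (4 equiv), DMF, 60 °C, 16 h
Reagents that add atoms: benzyl bromide, BrCc1ccccc1
Why: Double Williamson benzylation caps both phenols, so the forcing saponification that follows acts on an uncharged ring and gives an acid that does not decarboxylate.

**Step 10**
Reactants: 18 methyl 2,4-bis(benzyloxy)-6-pentylbenzoate
Product: 19 2,4-bis(benzyloxy)-6-pentylbenzoic acid
Conditions: KOH (10 equiv), DMSO/H2O (4:1), 95 °C, 16 h; aq. HCl to pH 2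
Reagents that add atoms: potassium hydroxide, [K+].[OH-]
Why: Saponification (BAc2) of a hindered benzoate with hydroxide in hot aqueous DMSO is safe here, because the only other groups are ethers and the ether-protected acid tolerates both heat and acidification.

**Step 11**
Reactants: 19 2,4-bis(benzyloxy)-6-pentylbenzoic acid
Product: 20 2,4-dihydroxy-6-pentylbenzoic acid (olivetolic acid)
Conditions: H2 (1 atm), Pd/C (10 wt % Pd), EtOAc, rt, 3 h
Reagents that add atoms: none
Why: Catalytic hydrogenolysis frees both phenols under neutral conditions at room temperature, which avoids the decarboxylation that olivetolic acid suffers in hot acid or hot base.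

**Step 12**
Reactants: 20 2,4-dihydroxy-6-pentylbenzoic acid
Product: 21 benzyl 2,4-dihydroxy-6-pentylbenzoate (benzyl olivetolate)
Conditions: BnBr (1.05 equiv), KHCO3 (1.2 equiv), DMF, rt, 16 h
Reagents that add atoms: benzyl bromide, BrCc1ccccc1
Why: SN2 alkylation of the carboxylate, in which KHCO3 ionises only the carboxylic acid (pKa about 3) and not the phenols, so only the benzyl ester forms.

**Step 13**
Reactants: 11 2-(benzyloxy)-4-methoxy-6-[(2-pentyl-1,3-dioxolan-2-yl)methyl]benzoic acid; 21 benzyl 2,4-dihydroxy-6-pentylbenzoate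
Product: 23 benzyl 4-({2-(benzyloxy)-4-methoxy-6-[(2-pentyl-1,3-dioxolan-2-yl)methyl]benzoyl}oxy)-2-hydroxy-6-pentylbenzoate, via O-acylisourea 22 (not isolated)
Conditions: N,N'-dicyclohexylcarbodiimide (1.2 equiv), 4-(dimethylamino)pyridine (0.3 equiv), CH2Cl2, 0 °C to rt, 16 h
Reagents that add atoms: none
Why: Steglich esterification, in which the acyl group of 22 is passed through the acylpyridinium ion to the free 4-OH of 21, the 2-OH being hydrogen-bonded to and shielded by the benzyl ester, while the ketal keeps the activated acid from closing to an isocoumarin.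

**Step 14**
Reactants: 23 benzyl 4-({2-(benzyloxy)-4-methoxy-6-[(2-pentyl-1,3-dioxolan-2-yl)methyl]benzoyl}oxy)-2-hydroxy-6-pentylbenzoate
Product: 24 benzyl 4-{[2-(benzyloxy)-4-methoxy-6-(2-oxoheptyl)benzoyl]oxy}-2-hydroxy-6-pentylbenzoate
Conditions: 1 M aq. HCl/THF (1:4), rt, 6 h
Reagents that add atoms: water, O
Why: Acid-catalysed ketal hydrolysis at room temperature is much faster than hydrolysis of the hindered aryl ester, the benzyl ester or the ethers, so only the ketone is unmasked.

**Step 15**
Reactants: 24 benzyl 4-{[2-(benzyloxy)-4-methoxy-6-(2-oxoheptyl)benzoyl]oxy}-2-hydroxy-6-pentylbenzoate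
Product: 25 2-hydroxy-4-{[2-hydroxy-4-methoxy-6-(2-oxoheptyl)benzoyl]oxy}-6-pentylbenzoic acid (target)
Conditions: H2 (1 atm), Pd/C (10 wt % Pd), EtOAc, rt, 3 h
Reagents that add atoms: none
Why: Catalytic hydrogenolysis cleaves the benzyl ether and the benzyl ester under neutral conditions that leave the dialkyl ketone, the depside aryl ester and the aryl methyl ether untouched.

**Compound list**
1 | hexanoyl chloride | CCCCCC(=O)Cl | starting material
2 | N,O-dimethylhydroxylamine hydrochloride | CNOC.Cl | starting material
3 | N-methoxy-N-methylhexanamide | CCCCCC(=O)N(C)OC | intermediate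
4 | methyl 2,4-dihydroxy-6-methylbenzoate (methyl orsellinate) | COC(=O)c1c(C)cc(O)cc1O | starting material
5 | methyl 2-hydroxy-4-methoxy-6-methylbenzoate | COC(=O)c1c(C)cc(OC)cc1O | intermediate
6 | methyl 2-(benzyloxy)-4-methoxy-6-methylbenzoate | COC(=O)c1c(C)cc(OC)cc1OCc1ccccc1 | intermediate
7 | [3-(benzyloxy)-5-methoxy-2-(methoxycarbonyl)benzyl]lithium (lithiated toluate, not isolated) | [Li]Cc1cc(OC)cc(OCc2ccccc2)c1C(=O)OC | intermediate
8 | lithium 1-[3-(benzyloxy)-5-methoxy-2-(methoxycarbonyl)phenyl]-2-[methoxy(methyl)amino]heptan-2-olate (racemic, not isolated) | CCCCCC(O[Li])(Cc1cc(OC)cc(OCc2ccccc2)c1C(=O)OC)N(C)OC | intermediate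
9 | methyl 2-(benzyloxy)-4-methoxy-6-(2-oxoheptyl)benzoate | CCCCCC(=O)Cc1cc(OC)cc(OCc2ccccc2)c1C(=O)OC | intermediate
10 | methyl 2-(benzyloxy)-4-methoxy-6-[(2-pentyl-1,3-dioxolan-2-yl)methyl]benzoate | CCCCCC1(Cc2cc(OC)cc(OCc3ccccc3)c2C(=O)OC)OCCO1 | intermediate
11 | 2-(benzyloxy)-4-methoxy-6-[(2-pentyl-1,3-dioxolan-2-yl)methyl]benzoic acid | CCCCCC1(Cc2cc(OC)cc(OCc3ccccc3)c2C(=O)O)OCCO1 | intermediate
12 | dimethyl malonate | COC(=O)CC(=O)OC | starting material
13 | (E)-non-3-en-2-one | CCCCC/C=C/C(C)=O | starting material
14 | dimethyl 2-(2-oxononan-4-yl)propanedioate (racemic, not isolated) | CCCCCC(CC(C)=O)C(C(=O)OC)C(=O)OC | intermediate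
15 | methyl 2-hydroxy-4-oxo-6-pentylcyclohex-2-ene-1-carboxylate (racemic, mainly trans, drawn flat because both centres vanish in step 8) | CCCCCC1CC(=O)C=C(O)C1C(=O)OC | intermediate
16 | methyl 3-bromo-2-hydroxy-4-oxo-6-pentylcyclohex-2-ene-1-carboxylate (racemic, not isolated) | CCCCCC1CC(=O)C(Br)=C(O)C1C(=O)OC | intermediate
17 | methyl 2,4-dihydroxy-6-pentylbenzoate (methyl olivetolate) | CCCCCc1cc(O)cc(O)c1C(=O)OC | intermediate
18 | methyl 2,4-bis(benzyloxy)-6-pentylbenzoate | CCCCCc1cc(OCc2ccccc2)cc(OCc2ccccc2)c1C(=O)OC | intermediate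
19 | 2,4-bis(benzyloxy)-6-pentylbenzoic acid | CCCCCc1cc(OCc2ccccc2)cc(OCc2ccccc2)c1C(=O)O | intermediate
20 | 2,4-dihydroxy-6-pentylbenzoic acid (olivetolic acid) | CCCCCc1cc(O)cc(O)c1C(=O)O | intermediate
21 | benzyl 2,4-dihydroxy-6-pentylbenzoate | CCCCCc1cc(O)cc(O)c1C(=O)OCc1ccccc1 | intermediate
22 | O-{2-(benzyloxy)-4-methoxy-6-[(2-pentyl-1,3-dioxolan-2-yl)methyl]benzoyl}-N,N'-dicyclohexylisourea (not isolated) | CCCCCC1(Cc2cc(OC)cc(OCc3ccccc3)c2C(=O)OC(=NC2CCCCC2)NC2CCCCC2)OCCO1 | intermediate
23 | benzyl 4-({2-(benzyloxy)-4-methoxy-6-[(2-pentyl-1,3-dioxolan-2-yl)methyl]benzoyl}oxy)-2-hydroxy-6-pentylbenzoate | CCCCCC1(Cc2cc(OC)cc(OCc3ccccc3)c2C(=O)Oc2cc(O)c(C(=O)OCc3ccccc3)c(CCCCC)c2)OCCO1 | intermediate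
24 | benzyl 4-{[2-(benzyloxy)-4-methoxy-6-(2-oxoheptyl)benzoyl]oxy}-2-hydroxy-6-pentylbenzoate | CCCCCC(=O)Cc1cc(OC)cc(OCc2ccccc2)c1C(=O)Oc1cc(O)c(C(=O)OCc2ccccc2)c(CCCCC)c1 | intermediate
25 | 2-hydroxy-4-{[2-hydroxy-4-methoxy-6-(2-oxoheptyl)benzoyl]oxy}-6-pentylbenzoic acid (achiral) | CCCCCC(=O)Cc1cc(OC)cc(O)c1C(=O)Oc1cc(O)c(C(=O)O)c(CCCCC)c1 | target

**Total step count:** 15.
**Longest linear sequence:** 9 steps (steps 7–15, from 12 and 13 to 25). The ring A branch takes 8 steps (steps 2–6 and 13–15).

**The three steps most likely to fail**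

Step 4. The risks are proton transfer from the enolisable amide 3 to anion 7, attack of 7 on the ester of unreacted 6, and base-induced cyclisation of the product. The fallback sets out from 6 and comes back at 9.
- The same anion (LiN(iPr)2, THF, −78 °C to rt) is trapped with the non-enolisable electrophile dimethyl carbonate to give methyl 2-(benzyloxy)-4-methoxy-6-(2-methoxy-2-oxoethyl)benzoate F1.
- The much more acidic arylacetate position of F1 is deprotonated with LiN(SiMe3)2 (2.1 equiv, THF, −78 °C) and C-acylated with hexanoyl chloride 1 in a true ester-enolate Claisen acylation. This gives methyl 2-(benzyloxy)-4-methoxy-6-(1-methoxy-1,3-dioxooctan-2-yl)benzoate F2.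
- Krapcho demethoxycarbonylation (LiCl, wet DMSO, 120 °C) then removes the extra ester and delivers 9.

Step 8. The risks are over-bromination of the electron-rich product and HBr-induced loss of the ester, which make the yield of the one-equivalent bromination variable. The fallback sets out from 15 and comes back at 17.
- 15 is deliberately over-brominated and aromatised with Br2 (3 equiv) in AcOH at rt. This gives the stable, crystalline methyl 3,5-dibromo-2,4-dihydroxy-6-pentylbenzoate F3.
- Both ring bromines are then removed reductively (H2, Pd/C, NaOAc, MeOH, rt) to give 17.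

Step 13. Acid 11 is doubly ortho-substituted, so acyl transfer is slow and N-acylurea formation competes. The free acid can also attack its own ketal. The fallback sets out from 9 and comes back at 24, bypassing 10, 11 and 23 and so also the ketal cleavage of step 14.
- 9 is saponified directly (KOH, DMSO/H2O, 60 °C; cold dilute HCl) to the less hindered 2-(benzyloxy)-4-methoxy-6-(2-oxoheptyl)benzoic acid F4.
- F4 is condensed with 21 using N,N'-dicyclohexylcarbodiimide in dry toluene at rt without any amine base. Enolisation, and with it isocoumarin formation, stays slow, and 24 forms directly.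

**Further compounds**
F1 | step 4 | methyl 2-(benzyloxy)-4-methoxy-6-(2-methoxy-2-oxoethyl)benzoate | COC(=O)Cc1cc(OC)cc(OCc2ccccc2)c1C(=O)OC
F2 | step 4 | methyl 2-(benzyloxy)-4-methoxy-6-(1-methoxy-1,3-dioxooctan-2-yl)benzoate (racemic) | CCCCCC(=O)C(C(=O)OC)c1cc(OC)cc(OCc2ccccc2)c1C(=O)OC
F3 | step 8 | methyl 3,5-dibromo-2,4-dihydroxy-6-pentylbenzoate | CCCCCc1c(Br)c(O)c(Br)c(O)c1C(=O)OC
F4 | step 13 | 2-(benzyloxy)-4-methoxy-6-(2-oxoheptyl)benzoic acid | CCCCCC(=O)Cc1cc(OC)cc(OCc2ccccc2)c1C(=O)O
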